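**Retrosynthetic overview**

1. Target ⇒ (O-demethylation, twofold formylation, hydrogenation) ⇒ C7'–CH2 bond by exo methallylation of the C7' benzylic cation of the bridged benzoxepine ⇒ C1–O and C10–H by anti addition of the ortho-phenol O–H across a C1=C10 alkene (oxepane, fourth and last ring).
2. Feature on which the strategy rests: the C1–C10 bond of the cycloheptane, where C1 is the O-bearing cyclopentane/cycloheptane fusion carbon and C10 the CH(CH3) carbon tied back through C9–C8 to the cis-fused gem-dimethylcyclopropane (C6/C7/C11). It is taken back to a tetrasubstituted C1=C10 alkene and then to a cyclopentanone (C1=O) and a methyl ketone (C10=O), joined by McMurry coupling (cycloheptene, third ring).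
3. Diketone ⇐ cyclopentenone by ring-closing metathesis (second ring) ⇐ C4–C5 bond, with quaternary C4 and C5 set together by an Ireland–Claisen rearrangement with chirality transfer from an (R)-lactate-derived allylic alcohol.
4. The cyclopropane (first ring), C5–C11 and the C10 methyl ketone arm come intact from ozonised (+)-2-carene, homologated by one carbon (C1) to a cyclopropylacetic acid.

Key step: step 19

Remark: atom labels are C1 (O-bearing fusion carbon), C2/C3 (cyclopentane CH2), C4 (quaternary), C5 (fusion CH), C6/C7 (cyclopropane CH), C8/C9 (cycloheptane CH2), C10 (CH–CH3), C11 (CMe2), C7' (benzylic), C1'–C6' (aryl); lithiation of 32 is assumed to occur between OMOM and OMe, as the stronger MOM director predicts.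

**Fragment A: cyclopropylacetic acid from (+)-2-carene**

Step 1
Reactants: 1 (+)-2-carene
Product: 3 (1S,3R)-2,2-dimethyl-3-(3-oxobutyl)cyclopropane-1-carbaldehyde, via secondary ozonide 2 (not isolated)
Conditions: O3, CH2Cl2, −78 °C; then Me2S, −78 °C → rt
Reagents that add atoms: ozone, [O-][O+]=O
Why: Ozonolysis with reductive work-up cleaves the only C=C to the keto aldehyde, and the two cyclopropane stereocentres (future C6 and C7) are carried over from carene untouched.

Step 2
Reactants: 3 (1S,3R)-2,2-dimethyl-3-(3-oxobutyl)cyclopropane-1-carbaldehyde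
Product: 4 4-[(1R,3S)-3-ethenyl-2,2-dimethylcyclopropyl]butan-2-one
Conditions: Ph3PCH3Br, KHMDS, THF, 0 °C; then 3, −78 → 0 °C
Reagents that add atoms: methyltriphenylphosphonium bromide (as its ylide), C[P+](c1ccccc1)(c1ccccc1)c1ccccc1.[Br-]
Why: Wittig methylenation with one equivalent of the non-stabilised ylide at −78 °C should take the aldehyde far faster than the methyl ketone and before base-mediated epimerisation or aldol reaction; the new carbon is the future C1.

Step 3
Reactants: 4 4-[(1R,3S)-3-ethenyl-2,2-dimethylcyclopropyl]butan-2-one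
Product: 5 2-{2-[(1R,3S)-3-ethenyl-2,2-dimethylcyclopropyl]ethyl}-2-methyl-1,3-dioxolane
Conditions: HOCH2CH2OH, PPTS (cat.), benzene, reflux (Dean–Stark)
Reagents that add atoms: ethylene glycol, OCCO
Why: Acid-catalysed ketalisation masks the future C10 ketone against the borane, enolate and Grignard steps, and PPTS is too weak to open the vinylcyclopropane.

Step 4
Reactants: 5 2-{2-[(1R,3S)-3-ethenyl-2,2-dimethylcyclopropyl]ethyl}-2-methyl-1,3-dioxolane
Product: 7 2-{(1S,3R)-2,2-dimethyl-3-[2-(2-methyl-1,3-dioxolan-2-yl)ethyl]cyclopropyl}ethan-1-ol, via B-alkyl-9-BBN 6 (not isolated)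
Conditions: 9-BBN, THF, 0 °C → rt; then NaOH, H2O2, 0 °C → rt
Reagents that add atoms: hydrogen peroxide, OO
Why: Brown hydroboration–oxidation puts boron on the terminal carbon of the monosubstituted alkene, so no ring-opening cyclopropylcarbinyl borane forms and the primary alcohol results.

Step 5
Reactants: 7 2-{(1S,3R)-2,2-dimethyl-3-[2-(2-methyl-1,3-dioxolan-2-yl)ethyl]cyclopropyl}ethan-1-ol
Product: 8 2-{(1S,3R)-2,2-dimethyl-3-[2-(2-methyl-1,3-dioxolan-2-yl)ethyl]cyclopropyl}acetic acid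
Conditions: TEMPO (cat.), NaOCl (cat.), NaClO2, MeCN/phosphate buffer (pH 6.7), 35 °C
Reagents that add atoms: sodium chlorite, [Na+].[O-]Cl=O
Why: The buffered TEMPO/chlorite oxidation takes a primary alcohol to the acid near neutral pH, where the dioxolane should survive.

**Fragment B: chiral allylic alcohol from methyl (R)-lactate**

Step 6
Reactants: 9 methyl (R)-lactate
Product: 10 methyl (2R)-2-[(tert-butyldimethylsilyl)oxy]propanoate
Conditions: TBSCl, imidazole, DMF, rt
Reagents that add atoms: tert-butyldimethylsilyl chloride, CC(C)(C)[Si](C)(C)Cl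
Why: Standard imidazole-promoted silylation of the secondary alcohol, without touching the stereocentre.

Step 7
Reactants: 10 methyl (2R)-2-[(tert-butyldimethylsilyl)oxy]propanoate
Product: 11 (2R)-2-[(tert-butyldimethylsilyl)oxy]propanal
Conditions: DIBAL-H, CH2Cl2, −78 °C; Rochelle salt
Reagents that add atoms: none
Why: DIBAL half-reduction of an α-silyloxy ester stops at the aldehyde because the tetrahedral aluminate is stable at −78 °C, and it does not racemise the α-centre.

Step 8
Reactants: 11 (2R)-2-[(tert-butyldimethylsilyl)oxy]propanal; 12 ethyl 2-(triphenyl-λ5-phosphanylidene)propanoate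
Product: 13 ethyl (2E,4R)-4-[(tert-butyldimethylsilyl)oxy]-2-methylpent-2-enoate
Conditions: CH2Cl2, rt
Reagents that add atoms: none
Why: Wittig olefination with the stabilised ylide gives the E-trisubstituted enoate, which places the carbinol carbon cis to the vinylic methyl group (future C4 methyl).

Step 9
Reactants: 13 ethyl (2E,4R)-4-[(tert-butyldimethylsilyl)oxy]-2-methylpent-2-enoate
Product: 14 (2E,4R)-4-[(tert-butyldimethylsilyl)oxy]-2-methylpent-2-en-1-ol
Conditions: DIBAL-H (2.2 equiv), CH2Cl2, −78 °C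
Reagents that add atoms: none
Why: DIBAL 1,2-reduction of the enoate gives the allylic alcohol (future C7') without moving the double bond.

Step 10
Reactants: 14 (2E,4R)-4-[(tert-butyldimethylsilyl)oxy]-2-methylpent-2-en-1-ol
Product: 15 (2E,4R)-4-[(tert-butyldimethylsilyl)oxy]-1-[(tert-butyldiphenylsilyl)oxy]-2-methylpent-2-ene
Conditions: TBDPSCl, imidazole, CH2Cl2, rt
Reagents that add atoms: tert-butyl(chloro)diphenylsilane, CC(C)(C)[Si](Cl)(c1ccccc1)c1ccccc1
Why: Silylation installs the robust TBDPS ether that is to ride through enolate, Grignard, metathesis and low-valent titanium chemistry.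

Step 11
Reactants: 15 (2E,4R)-4-[(tert-butyldimethylsilyl)oxy]-1-[(tert-butyldiphenylsilyl)oxy]-2-methylpent-2-ene
Product: 16 (2R,3E)-5-[(tert-butyldiphenylsilyl)oxy]-4-methylpent-3-en-2-ol
Conditions: CSA (cat.), MeOH/CH2Cl2, 0 °C
Reagents that add atoms: none
Why: Acid-catalysed methanolysis should remove the secondary TBS ether selectively, because the TBDPS ether is about two orders of magnitude more stable to acid.

**Union and cyclopentanone**

Step 12
Reactants: 8 2-{(1S,3R)-2,2-dimethyl-3-[2-(2-methyl-1,3-dioxolan-2-yl)ethyl]cyclopropyl}acetic acid; 16 (2R,3E)-5-[(tert-butyldiphenylsilyl)oxy]-4-methylpent-3-en-2-ol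
Product: 17 (2R,3E)-5-[(tert-butyldiphenylsilyl)oxy]-4-methylpent-3-en-2-yl 2-{(1S,3R)-2,2-dimethyl-3-[2-(2-methyl-1,3-dioxolan-2-yl)ethyl]cyclopropyl}acetate
Conditions: DCC, DMAP (cat.), CH2Cl2, 0 °C → rt
Reagents that add atoms: none
Why: Steglich esterification joins the fragments under neutral conditions that spare the ketal and do not ionise the allylic alcohol.

Step 13
Reactants: 17 (2R,3E)-5-[(tert-butyldiphenylsilyl)oxy]-4-methylpent-3-en-2-yl 2-{(1S,3R)-2,2-dimethyl-3-[2-(2-methyl-1,3-dioxolan-2-yl)ethyl]cyclopropyl}acetate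
Product: 20 (2R,3S,4E)-3-{[(tert-butyldiphenylsilyl)oxy]methyl}-2-{(1R,3R)-2,2-dimethyl-3-[2-(2-methyl-1,3-dioxolan-2-yl)ethyl]cyclopropyl}-3-methylhex-4-enoic acid, via silyl ketene acetal 18 (not isolated), via trimethylsilyl ester 19 (not isolated)
Conditions: LDA, THF/HMPA (4:1), −78 °C; TMSCl, −78 → 50 °C; aq. NaOH, then citric acid to pH 5
Reagents that add atoms: none
Why: Ireland–Claisen rearrangement in which LDA/THF–HMPA gives the enolate with cyclopropyl cis to O–Li and ketene acetal 18 rearranges through a chair with the carbinol methyl, the cyclopropyl and the CH2OTBDPS groups all equatorial, so the (R)-carbinol centre is transferred to C5 and to quaternary C4 (cyclopropyl ending trans to CH2OTBDPS) while an E-propenyl group is left on C4.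

Step 14
Reactants: 20 (2R,3S,4E)-3-{[(tert-butyldiphenylsilyl)oxy]methyl}-2-{(1R,3R)-2,2-dimethyl-3-[2-(2-methyl-1,3-dioxolan-2-yl)ethyl]cyclopropyl}-3-methylhex-4-enoic acid
Product: 22 (2R,3S,4E)-3-{[(tert-butyldiphenylsilyl)oxy]methyl}-2-{(1R,3R)-2,2-dimethyl-3-[2-(2-methyl-1,3-dioxolan-2-yl)ethyl]cyclopropyl}-N-methoxy-N,3-dimethylhex-4-enamide, via acyl imidazole 21 (not isolated)
Conditions: CDI, CH2Cl2, rt; then MeNHOMe·HCl, rt → 40 °C
Reagents that add atoms: N,O-dimethylhydroxylamine hydrochloride, CNOC.Cl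
Why: CDI activation followed by aminolysis gives the Weinreb amide without strong acid or base, so the ketal and the C5 centre are kept.

Step 15
Reactants: 22 (2R,3S,4E)-3-{[(tert-butyldiphenylsilyl)oxy]methyl}-2-{(1R,3R)-2,2-dimethyl-3-[2-(2-methyl-1,3-dioxolan-2-yl)ethyl]cyclopropyl}-N-methoxy-N,3-dimethylhex-4-enamide
Product: 23 (4R,5S,6E)-5-{[(tert-butyldiphenylsilyl)oxy]methyl}-4-{(1R,3R)-2,2-dimethyl-3-[2-(2-methyl-1,3-dioxolan-2-yl)ethyl]cyclopropyl}-5-methylocta-1,6-dien-3-one
Conditions: CH2=CHMgBr, THF, 0 °C; cold aq. NH4Cl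
Reagents that add atoms: vinylmagnesium bromide, C=C[Mg]Br
Why: Grignard addition to a Weinreb amide stops at the chelated tetrahedral adduct, so the vinyl ketone (C1=O with C2 attached) is released only on the cold quench.

Step 16
Reactants: 23 (4R,5S,6E)-5-{[(tert-butyldiphenylsilyl)oxy]methyl}-4-{(1R,3R)-2,2-dimethyl-3-[2-(2-methyl-1,3-dioxolan-2-yl)ethyl]cyclopropyl}-5-methylocta-1,6-dien-3-one
Product: 24 (4S,5R)-4-{[(tert-butyldiphenylsilyl)oxy]methyl}-5-{(1R,3R)-2,2-dimethyl-3-[2-(2-methyl-1,3-dioxolan-2-yl)ethyl]cyclopropyl}-4-methylcyclopent-2-en-1-one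
Conditions: Grubbs II (5 mol %), CH2Cl2 (5 mM), 40 °C
Reagents that add atoms: none
Why: Ring-closing metathesis of the vinyl ketone with the propenyl group forms the C2=C3 bond of a cyclopentenone and expels propene, under neutral conditions that leave C4 and C5 untouched.

Step 17
Reactants: 24 (4S,5R)-4-{[(tert-butyldiphenylsilyl)oxy]methyl}-5-{(1R,3R)-2,2-dimethyl-3-[2-(2-methyl-1,3-dioxolan-2-yl)ethyl]cyclopropyl}-4-methylcyclopent-2-en-1-one
Product: 25 (2R,3S)-3-{[(tert-butyldiphenylsilyl)oxy]methyl}-2-{(1R,3R)-2,2-dimethyl-3-[2-(2-methyl-1,3-dioxolan-2-yl)ethyl]cyclopropyl}-3-methylcyclopentan-1-one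
Conditions: H2 (1 atm), 10% Pd/C, EtOAc, rt
Reagents that add atoms: none
Why: Catalytic hydrogenation saturates the enone C=C, and the isolated trialkylcyclopropane, the silyl ether and the ketal should be inert at 1 atm.

Step 18
Reactants: 25 (2R,3S)-3-{[(tert-butyldiphenylsilyl)oxy]methyl}-2-{(1R,3R)-2,2-dimethyl-3-[2-(2-methyl-1,3-dioxolan-2-yl)ethyl]cyclopropyl}-3-methylcyclopentan-1-one
Product: 26 (2R,3S)-3-{[(tert-butyldiphenylsilyl)oxy]methyl}-2-[(1R,3R)-2,2-dimethyl-3-(3-oxobutyl)cyclopropyl]-3-methylcyclopentan-1-one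
Conditions: PPTS, acetone/H2O (4:1), 50 °C
Reagents that add atoms: water, O
Why: Mild acid-catalysed ketal hydrolysis frees the C10 methyl ketone while the TBDPS ether stays and C5 is not enolised to any extent that matters.

**Key step**

Step 19
Reactants: 26 (2R,3S)-3-{[(tert-butyldiphenylsilyl)oxy]methyl}-2-[(1R,3R)-2,2-dimethyl-3-(3-oxobutyl)cyclopropyl]-3-methylcyclopentan-1-one
Product: 28 (4S,5S,6R,7R)-4-{[(tert-butyldiphenylsilyl)oxy]methyl}aromadendr-1(10)-ene, via titanium pinacolate 27 (not isolated)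
Conditions: TiCl3(DME)1.5, Zn–Cu, DME, reflux; 26 added over 36 h by syringe pump (final 3 mM), then reflux 6 h
Reagents that add atoms: none
Why: Low-valent titanium transfers single electrons to both carbonyls, the C1 and C10 ketyls combine on the metal to the pinacolate 27, and at reflux both C–O bonds are cleaved to leave the tetrasubstituted C1=C10 alkene. This is the intramolecular McMurry coupling of a diketone to a cycloalkene, well documented for seven-membered rings. The cycloheptene closes by radical–radical union of the two carbonyl carbons, and the cis-cyclopropane holds both chains on one face of the three-membered ring so the carbonyls start close together. No new stereocentre is formed, since C1 and C10 both become sp2. The step needs cyclisation to beat intermolecular coupling and needs the cyclopropane and C5 to survive: slow addition at high dilution serves the first, neither ketyl carbon is bonded directly to the cyclopropane (C5 and C8–C9 lie between) so cyclopropylcarbinyl ring opening is not open to them, and C5 already has the arrangement that is both kinetically installed and thermodynamically preferred (cyclopropyl trans to the bulkier silyloxymethyl group), so enolisation should not erode it.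

**Aryl ketone, oxepane closure and end game**

Step 20
Reactants: 28 (4S,5S,6R,7R)-4-{[(tert-butyldiphenylsilyl)oxy]methyl}aromadendr-1(10)-ene
Product: 29 (4S,5S,6R,7R)-4-(hydroxymethyl)aromadendr-1(10)-ene
Conditions: TBAF, THF, rt → 45 °C
Reagents that add atoms: none
Why: Fluoride-mediated desilylation frees the neopentyl C7' alcohol without acid, so the tetrasubstituted alkene is not protonated.

Step 21
Reactants: 29 (4S,5S,6R,7R)-4-(hydroxymethyl)aromadendr-1(10)-ene
Product: 30 (4S,5S,6R,7R)-aromadendr-1(10)-ene-4-carbaldehyde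
Conditions: Dess–Martin periodinane, NaHCO3, CH2Cl2, 0 °C → rt
Reagents that add atoms: none
Why: Dess–Martin oxidation gives the aldehyde on quaternary C4, which cannot enolise and so cannot lose configuration.

Step 22
Reactants: 31 3,5-dimethoxyphenol
Product: 32 1,3-dimethoxy-5-(methoxymethoxy)benzene
Conditions: MOMCl, iPr2NEt, CH2Cl2, 0 °C → rt
Reagents that add atoms: chloromethyl methyl ether, COCCl
Why: O-Alkylation gives the MOM ether, which is both a strong ortho-lithiation director and an acid-labile mask for the phenol that must later close the ether.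

Step 23
Reactants: 32 1,3-dimethoxy-5-(methoxymethoxy)benzene; 30 (4S,5S,6R,7R)-aromadendr-1(10)-ene-4-carbaldehyde
Product: 34 [2,4-dimethoxy-6-(methoxymethoxy)phenyl][(4S,5S,6R,7R)-aromadendr-1(10)-en-4-yl]methanol, via aryllithium 33 (not isolated)
Conditions: n-BuLi, TMEDA, THF, 0 °C; then 30, −78 → 0 °C
Reagents that add atoms: none
Why: Directed ortho-lithiation between OMOM and OMe followed by 1,2-addition to the non-enolisable aldehyde forms the C7'–C1' bond, and the new carbinol configuration does not matter because it is oxidised next.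

Step 24
Reactants: 34 [2,4-dimethoxy-6-(methoxymethoxy)phenyl][(4S,5S,6R,7R)-aromadendr-1(10)-en-4-yl]methanol
Product: 35 [2,4-dimethoxy-6-(methoxymethoxy)phenyl][(4S,5S,6R,7R)-aromadendr-1(10)-en-4-yl]methanone
Conditions: Dess–Martin periodinane, NaHCO3, CH2Cl2, rt
Reagents that add atoms: none
Why: Dess–Martin oxidation to the aryl ketone removes the ionisable benzylic alcohol, so the acid of the next step cannot generate a C7' cation that would attack the alkene.

Step 25
Reactants: 35 [2,4-dimethoxy-6-(methoxymethoxy)phenyl][(4S,5S,6R,7R)-aromadendr-1(10)-en-4-yl]methanone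
Product: 37 (1S,4S,5R,6R,7R,10S)-1,2'-epoxy-4',6'-dimethoxy bridged benzoxepin-7'-one (aromadendrane with C4–C7'(=O)–C1' and C1–O–C2'), via free phenol 36 (not isolated)
Conditions: TsOH·H2O (cat.), MeOH/CH2Cl2, 40 °C; evaporate; TfOH (10 mol %), CH2Cl2, −40 → 0 °C
Reagents that add atoms: none
Why: Acetal methanolysis frees the phenol and acid-catalysed Markovnikov hydroalkoxylation (the phenol–alkene closure used for chromans) follows, in which the phenol held on the H5 face of C4 can reach only that face of C1 (sets C1) and the proton is delivered to C10 on the opposite face (anti addition, sets C10).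

Step 26
Reactants: 37 (1S,4S,5R,6R,7R,10S)-1,2'-epoxy-4',6'-dimethoxy bridged benzoxepin-7'-one
Product: 38 (1S,4S,5R,6R,7R,10S)-1,2'-epoxy-4',6'-dimethoxy bridged benzoxepin-7'-ol
Conditions: LiAlH4, THF, 0 °C → rt
Reagents that add atoms: none
Why: Hydride reduction of the hindered aryl ketone gives the benzylic alcohol, whose configuration is irrelevant because it is ionised in the next step.

Step 27
Reactants: 38 (1S,4S,5R,6R,7R,10S)-1,2'-epoxy-4',6'-dimethoxy bridged benzoxepin-7'-ol; 39 methallyltrimethylsilane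
Product: 40 (1S,4R,5R,6R,7R,10S,7'R)-1,2'-epoxy-4',6'-dimethoxy-7'-(2-methylprop-2-en-1-yl) bridged benzoxepine
Conditions: BF3·OEt2 (cat.), CH2Cl2, −78 → −40 °C
Reagents that add atoms: none
Why: Hosomi–Sakurai allylation of the trioxygenated benzylic cation (no β-hydrogen, so no elimination) is expected from the exo face, the side of the one-carbon bridge C5 that carries only H towards the aryl bridge, which sets C7' with the side chain syn to C5 as in the target.

Step 28
Reactants: 40 (1S,4R,5R,6R,7R,10S,7'R)-1,2'-epoxy-4',6'-dimethoxy-7'-(2-methylprop-2-en-1-yl) bridged benzoxepine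
Product: 41 (1S,4R,5R,6R,7R,10S,7'R)-1,2'-epoxy-4',6'-dimethoxy-7'-isobutyl bridged benzoxepine
Conditions: H2 (1 atm), 10% Pd/C, EtOAc, rt
Reagents that add atoms: none
Why: Hydrogenation of the 1,1-disubstituted alkene gives the isobutyl group, and neither the cyclopropane nor the non-benzylic C1–O bond should be cleaved.

Step 29
Reactants: 41 (1S,4R,5R,6R,7R,10S,7'R)-1,2'-epoxy-4',6'-dimethoxy-7'-isobutyl bridged benzoxepine
Product: 42 (1S,4R,5R,6R,7R,10S,7'R)-1,2'-epoxy-3',5'-diformyl-4',6'-dimethoxy-7'-isobutyl bridged benzoxepine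
Conditions: Cl2CHOMe, TiCl4, CH2Cl2, −78 → 0 °C; then H2O
Reagents that add atoms: dichloromethyl methyl ether, COC(Cl)Cl; water, O
Why: Twofold Rieche formylation takes the only two aromatic C–H positions, each flanked by two alkoxy groups, as is known for 5,7-dialkoxychromans carrying a tertiary alkyl aryl ether.

Step 30
Reactants: 42 (1S,4R,5R,6R,7R,10S,7'R)-1,2'-epoxy-3',5'-diformyl-4',6'-dimethoxy-7'-isobutyl bridged benzoxepine
Product: 43 target, (1S,4R,5R,6R,7R,10S,7'R)-1,2'-epoxy-3',5'-diformyl-4',6'-dihydroxy-7'-isobutyl bridged benzoxepine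
Conditions: NaSEt, DMF, 110 °C; then 1 M HCl
Reagents that add atoms: none
Why: Thiolate SN2 O-demethylation attacks only the two methyl carbons (activated by the ortho/para formyl groups), whereas the tertiary C1–O ether cannot undergo SN2 and is not exposed to Lewis acid.

**Compound list**

1 | (+)-2-carene, (1S,6R)-3,7,7-trimethylbicyclo[4.1.0]hept-2-ene | CC1=C[C@H]2[C@@H](CC1)C2(C)C | starting material
2 | secondary ozonide of 1 (1,2,4-trioxolane; not isolated) | CC12OC(OO1)[C@H]3[C@@H](CC2)C3(C)C | intermediate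
3 | (1S,3R)-2,2-dimethyl-3-(3-oxobutyl)cyclopropane-1-carbaldehyde | CC(=O)CC[C@@H]1[C@H](C=O)C1(C)C | intermediate
4 | 4-[(1R,3S)-3-ethenyl-2,2-dimethylcyclopropyl]butan-2-one | CC(=O)CC[C@@H]1[C@H](C=C)C1(C)C | intermediate
5 | 2-{2-[(1R,3S)-3-ethenyl-2,2-dimethylcyclopropyl]ethyl}-2-methyl-1,3-dioxolane | CC1(CC[C@@H]2[C@H](C=C)C2(C)C)OCCO1 | intermediate
6 | B-alkyl-9-BBN adduct of 5 (boron on the terminal carbon; not isolated) | CC1(CC[C@@H]2[C@H](CCB3C4CCCC3CCC4)C2(C)C)OCCO1 | intermediate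
7 | 2-{(1S,3R)-2,2-dimethyl-3-[2-(2-methyl-1,3-dioxolan-2-yl)ethyl]cyclopropyl}ethan-1-ol | CC1(CC[C@@H]2[C@H](CCO)C2(C)C)OCCO1 | intermediate
8 | 2-{(1S,3R)-2,2-dimethyl-3-[2-(2-methyl-1,3-dioxolan-2-yl)ethyl]cyclopropyl}acetic acid | CC1(CC[C@@H]2[C@H](CC(=O)O)C2(C)C)OCCO1 | intermediate
9 | methyl (R)-lactate | C[C@@H](O)C(=O)OC | starting material
10 | methyl (2R)-2-[(tert-butyldimethylsilyl)oxy]propanoate | C[C@@H](O[Si](C)(C)C(C)(C)C)C(=O)OC | intermediate
11 | (2R)-2-[(tert-butyldimethylsilyl)oxy]propanal | C[C@@H](O[Si](C)(C)C(C)(C)C)C=O | intermediate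
12 | ethyl 2-(triphenyl-λ5-phosphanylidene)propanoate | CCOC(=O)C(C)=P(c1ccccc1)(c1ccccc1)c1ccccc1 | starting material
13 | ethyl (2E,4R)-4-[(tert-butyldimethylsilyl)oxy]-2-methylpent-2-enoate | CCOC(=O)/C(C)=C/[C@@H](C)O[Si](C)(C)C(C)(C)C | intermediate
14 | (2E,4R)-4-[(tert-butyldimethylsilyl)oxy]-2-methylpent-2-en-1-ol | OC/C(C)=C/[C@@H](C)O[Si](C)(C)C(C)(C)C | intermediate
15 | (2E,4R)-4-[(tert-butyldimethylsilyl)oxy]-1-[(tert-butyldiphenylsilyl)oxy]-2-methylpent-2-ene | CC(C)(C)[Si](OC/C(C)=C/[C@@H](C)O[Si](C)(C)C(C)(C)C)(c1ccccc1)c1ccccc1 | intermediate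
16 | (2R,3E)-5-[(tert-butyldiphenylsilyl)oxy]-4-methylpent-3-en-2-ol | C[C@@H](O)/C=C(\C)CO[Si](c1ccccc1)(c1ccccc1)C(C)(C)C | intermediate
17 | (2R,3E)-5-[(tert-butyldiphenylsilyl)oxy]-4-methylpent-3-en-2-yl 2-{(1S,3R)-2,2-dimethyl-3-[2-(2-methyl-1,3-dioxolan-2-yl)ethyl]cyclopropyl}acetate | CC1(CC[C@@H]2[C@H](CC(=O)O[C@H](C)/C=C(\C)CO[Si](c3ccccc3)(c3ccccc3)C(C)(C)C)C2(C)C)OCCO1 | intermediate
18 | trimethylsilyl ketene acetal of 17, cyclopropyl cis to OSiMe3 (not isolated) | CC1(CC[C@@H]2[C@H](/C=C(\O[Si](C)(C)C)O[C@H](C)/C=C(\C)CO[Si](c3ccccc3)(c3ccccc3)C(C)(C)C)C2(C)C)OCCO1 | intermediate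
19 | trimethylsilyl ester of 20 (not isolated) | CC1(CC[C@@H]2[C@H]([C@@H](C(=O)O[Si](C)(C)C)[C@@](C)(CO[Si](c3ccccc3)(c3ccccc3)C(C)(C)C)/C=C/C)C2(C)C)OCCO1 | intermediate
20 | (2R,3S,4E)-3-{[(tert-butyldiphenylsilyl)oxy]methyl}-2-{(1R,3R)-2,2-dimethyl-3-[2-(2-methyl-1,3-dioxolan-2-yl)ethyl]cyclopropyl}-3-methylhex-4-enoic acid | CC1(CC[C@@H]2[C@H]([C@@H](C(=O)O)[C@@](C)(CO[Si](c3ccccc3)(c3ccccc3)C(C)(C)C)/C=C/C)C2(C)C)OCCO1 | intermediate
21 | N-acyl imidazole of 20 (not isolated) | CC1(CC[C@@H]2[C@H]([C@@H](C(=O)n3ccnc3)[C@@](C)(CO[Si](c3ccccc3)(c3ccccc3)C(C)(C)C)/C=C/C)C2(C)C)OCCO1 | intermediate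
22 | N-methoxy-N-methyl amide of 20, (2R,3S,4E) | CC1(CC[C@@H]2[C@H]([C@@H](C(=O)N(C)OC)[C@@](C)(CO[Si](c3ccccc3)(c3ccccc3)C(C)(C)C)/C=C/C)C2(C)C)OCCO1 | intermediate
23 | (4R,5S,6E)-5-{[(tert-butyldiphenylsilyl)oxy]methyl}-4-{(1R,3R)-2,2-dimethyl-3-[2-(2-methyl-1,3-dioxolan-2-yl)ethyl]cyclopropyl}-5-methylocta-1,6-dien-3-one | CC1(CC[C@@H]2[C@H]([C@@H](C(=O)C=C)[C@@](C)(CO[Si](c3ccccc3)(c3ccccc3)C(C)(C)C)/C=C/C)C2(C)C)OCCO1 | intermediate
24 | (4S,5R)-4-{[(tert-butyldiphenylsilyl)oxy]methyl}-5-{(1R,3R)-2,2-dimethyl-3-[2-(2-methyl-1,3-dioxolan-2-yl)ethyl]cyclopropyl}-4-methylcyclopent-2-en-1-one | CC1(CC[C@@H]2[C@H]([C@H]3C(=O)C=C[C@]3(C)CO[Si](c4ccccc4)(c4ccccc4)C(C)(C)C)C2(C)C)OCCO1 | intermediate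
25 | (2R,3S)-3-{[(tert-butyldiphenylsilyl)oxy]methyl}-2-{(1R,3R)-2,2-dimethyl-3-[2-(2-methyl-1,3-dioxolan-2-yl)ethyl]cyclopropyl}-3-methylcyclopentan-1-one | CC1(CC[C@@H]2[C@H]([C@H]3C(=O)CC[C@]3(C)CO[Si](c4ccccc4)(c4ccccc4)C(C)(C)C)C2(C)C)OCCO1 | intermediate
26 | (2R,3S)-3-{[(tert-butyldiphenylsilyl)oxy]methyl}-2-[(1R,3R)-2,2-dimethyl-3-(3-oxobutyl)cyclopropyl]-3-methylcyclopentan-1-one (key-step precursor) | CC(=O)CC[C@@H]1[C@H]([C@H]2C(=O)CC[C@]2(C)CO[Si](c3ccccc3)(c3ccccc3)C(C)(C)C)C1(C)C | intermediate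
27 | titanium pinacolate of the C1/C10 diol (metal drawn as Ti; C1 and C10 configuration not defined; not isolated) | CC(C)(C)[Si](OC[C@@]1(C)CCC23O[Ti]OC2(C)CC[C@@H]2[C@H]([C@H]13)C2(C)C)(c1ccccc1)c1ccccc1 | intermediate
28 | (4S,5S,6R,7R)-4-{[(tert-butyldiphenylsilyl)oxy]methyl}aromadendr-1(10)-ene (key-step product) | CC(C)(C)[Si](OC[C@@]1(C)CCC2=C(C)CC[C@@H]3[C@H]([C@H]12)C3(C)C)(c1ccccc1)c1ccccc1 | intermediate
29 | (4S,5S,6R,7R)-4-(hydroxymethyl)aromadendr-1(10)-ene | OC[C@@]1(C)CCC2=C(C)CC[C@@H]3[C@H]([C@H]12)C3(C)C | intermediate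
30 | (4S,5S,6R,7R)-aromadendr-1(10)-ene-4-carbaldehyde | O=C[C@@]1(C)CCC2=C(C)CC[C@@H]3[C@H]([C@H]12)C3(C)C | intermediate
31 | 3,5-dimethoxyphenol | COc1cc(O)cc(OC)c1 | starting material
32 | 1,3-dimethoxy-5-(methoxymethoxy)benzene | COCOc1cc(OC)cc(OC)c1 | intermediate
33 | [2,4-dimethoxy-6-(methoxymethoxy)phenyl]lithium (not isolated) | [Li]c1c(OC)cc(OC)cc1OCOC | intermediate
34 | [2,4-dimethoxy-6-(methoxymethoxy)phenyl][(4S,5S,6R,7R)-aromadendr-1(10)-en-4-yl]methanol (C7' epimers) | COCOc1cc(OC)cc(OC)c1C(O)[C@@]1(C)CCC2=C(C)CC[C@@H]3[C@H]([C@H]12)C3(C)C | intermediate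
35 | [2,4-dimethoxy-6-(methoxymethoxy)phenyl][(4S,5S,6R,7R)-aromadendr-1(10)-en-4-yl]methanone | COCOc1cc(OC)cc(OC)c1C(=O)[C@@]1(C)CCC2=C(C)CC[C@@H]3[C@H]([C@H]12)C3(C)C | intermediate
36 | (2-hydroxy-4,6-dimethoxyphenyl)[(4S,5S,6R,7R)-aromadendr-1(10)-en-4-yl]methanone (not isolated) | COc1cc(O)c(C(=O)[C@@]2(C)CCC3=C(C)CC[C@@H]4[C@H]([C@H]23)C4(C)C)c(OC)c1 | intermediate
37 | (1S,4S,5R,6R,7R,10S)-1,2'-epoxy-4',6'-dimethoxy bridged benzoxepin-7'-one | O=C1c2c(OC)cc(OC)cc2O[C@]23CC[C@@]1(C)[C@H]2[C@H]1[C@@H](CC[C@@H]3C)C1(C)C | intermediate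
38 | (1S,4S,5R,6R,7R,10S)-1,2'-epoxy-4',6'-dimethoxy bridged benzoxepin-7'-ol (C7' configuration immaterial) | OC1c2c(OC)cc(OC)cc2O[C@]23CC[C@@]1(C)[C@H]2[C@H]1[C@@H](CC[C@@H]3C)C1(C)C | intermediate
39 | methallyltrimethylsilane | C=C(C)C[Si](C)(C)C | starting material
40 | (1S,4R,5R,6R,7R,10S,7'R)-1,2'-epoxy-4',6'-dimethoxy-7'-(2-methylprop-2-en-1-yl) bridged benzoxepine | C=C(C)C[C@H]1c2c(OC)cc(OC)cc2O[C@]23CC[C@@]1(C)[C@H]2[C@H]1[C@@H](CC[C@@H]3C)C1(C)C | intermediate
41 | (1S,4R,5R,6R,7R,10S,7'R)-1,2'-epoxy-4',6'-dimethoxy-7'-isobutyl bridged benzoxepine | CC(C)C[C@H]1c2c(OC)cc(OC)cc2O[C@]23CC[C@@]1(C)[C@H]2[C@H]1[C@@H](CC[C@@H]3C)C1(C)C | intermediate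
42 | (1S,4R,5R,6R,7R,10S,7'R)-1,2'-epoxy-3',5'-diformyl-4',6'-dimethoxy-7'-isobutyl bridged benzoxepine | CC(C)C[C@H]1c2c(OC)c(C=O)c(OC)c(C=O)c2O[C@]23CC[C@@]1(C)[C@H]2[C@H]1[C@@H](CC[C@@H]3C)C1(C)C | intermediate
43 | CNP0189833.2, (1S,4R,5R,6R,7R,10S,7'R) | CC(C)C[C@H]1c2c(O)c(C=O)c(O)c(C=O)c2O[C@]23CC[C@@]1(C)[C@H]2[C@H]1[C@@H](CC[C@@H]3C)C1(C)C | target

**Totals**

Total step count: 30. Longest linear sequence: 24 steps (from 9 through steps 6–11, 12–21 and 23–30).

**Three steps most likely to fail**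

Step 19 (McMurry closure). The ketyls may couple between molecules to give oligomers, the hindered ditertiary pinacolate may resist deoxygenation so the reaction stalls at the diol, or C5 may epimerise through a titanium enolate. The fallback sets out from 26 and separates C–C bond formation from deoxygenation. SmI2/HMPA in THF at high dilution should cyclise the diketone to the cis-1,10-diol F1. Thiocarbonyldiimidazole with DMAP in hot toluene converts this to the cyclic thionocarbonate F2. Corey–Winter fragmentation with trimethyl phosphite at reflux (or the diazaphospholidine variant at 40 °C) then gives the alkene, and the route is rejoined at 28.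

Step 25 (phenol closure). A 1,2-hydride shift from C5 to the C1 cation would give a cyclopropylcarbinyl cation and a ring-opened or rearranged skeleton; the alkene may also migrate, and the proton may reach C10 from both faces. The fallback sets out from 35. The MOM group is removed as in the first stage of step 25 and the phenol 36 is isolated. N-(Phenylseleno)phthalimide with catalytic CSA in CH2Cl2 at −78 °C should form the seleniranium ion on the face away from the tether, and anti opening by the phenol at C1 gives the C10-phenylselanyl ether F3. Bu3SnH/AIBN in toluene at 80 °C replaces selenium by hydrogen, delivered to the C10 radical from the face away from the aryl ether, and the route is rejoined at 37.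

Step 29 (Rieche formylation). TiCl4 may ionise the tertiary alkyl aryl ether at C1, leading to ring reopening, elimination or cyclopropane rearrangement, or the reaction may stop after one formyl group. The fallback sets out from 41 and uses no Lewis acid. NBS (2.1 equiv) in MeCN at 0 °C should brominate both free aromatic positions to give the 3',5'-dibromide F4. Double bromine–lithium exchange with t-BuLi (4.4 equiv) in THF at −78 °C and a DMF quench gives the dialdehyde, and the route is rejoined at 42.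

**Further compounds**

F1 | step 19 | cis-1,10-diol from pinacol cyclisation of 26 (4S,5R,6R,7R; C1 and C10 hydroxyls cis) | CC(C)(C)[Si](OC[C@@]1(C)CCC2(O)C(C)(O)CC[C@@H]3[C@H]([C@H]12)C3(C)C)(c1ccccc1)c1ccccc1
F2 | step 19 | cyclic 1,10-thionocarbonate of F1 | CC(C)(C)[Si](OC[C@@]1(C)CCC23OC(=S)OC2(C)CC[C@@H]2[C@H]([C@H]13)C2(C)C)(c1ccccc1)c1ccccc1
F3 | step 25 | 10-(phenylselanyl) derivative of 37 (Se anti to the C1–O bond) | O=C1c2c(OC)cc(OC)cc2O[C@]23CC[C@@]1(C)[C@H]2[C@H]1[C@@H](CC[C@@]3(C)[Se]c4ccccc4)C1(C)C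
F4 | step 29 | 3',5'-dibromide of 41 | CC(C)C[C@H]1c2c(OC)c(Br)c(OC)c(Br)c2O[C@]23CC[C@@]1(C)[C@H]2[C@H]1[C@@H](CC[C@@H]3C)C1(C)C
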